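**Plan**

1. Retrosynthesis, chain numbered C1 (ketone carbon) to C8: the aryl–C1 bond is cut first (aryllithium plus Weinreb amide), then C5–C6 (alkylzinc plus alkenyl bromide). What remains is the C1–C5 unit with its 3-methyl group, that is (R)-mevalonolactone.
2. Enabling feature: C3 carries CH3, OH and two CH2 arms (C2 and C4) and lies in no ring; the only ring, the benzene ring, hangs on C1. Writing both C1 and C5 as carboxyl carbons turns the core into prochiral dimethyl 3-hydroxy-3-methylglutarate.
3. Forward: esterase monohydrolysis of the diester, LiBH4 reduction of the surviving ester arm with lactonisation, Weinreb aminolysis, iodination at C5, O-silylation and Negishi coupling for C5–C6. Monolithiated bis-MOM 2,5-dibromohydroquinone is then acylated at C1 and the product is unmasked with acid.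
4. No ring is constructed: the benzene ring is bought, and the δ-lactone is a transient device that keeps the two arms different.
5. Stereochemistry: the single stereocentre C3 comes from the enzyme's choice between two enantiotopic ester arms. No bond to C3 is made or broken afterwards; the (S) descriptor of the half-ester becomes (R) in the target only through CIP priority changes.

Key step: step 1

Assumption: pig liver esterase is taken to hydrolyse the pro-R CH2CO2CH3 arm of 1, giving the (S)-half-ester 2, and diester 1 is taken to be a catalogue compound.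

Abbreviations: MOM = methoxymethyl, TES = triethylsilyl, dppf = 1,1'-bis(diphenylphosphino)ferrocene.

**Route**

Step 1
Reactants: 1 dimethyl 3-hydroxy-3-methylglutarate
Product: 2 (3S)-3-hydroxy-5-methoxy-3-methyl-5-oxopentanoic acid
Conditions: pig liver esterase, 0.1 M KH2PO4/K2HPO4 buffer pH 7.0, 25 °C, pH-stat with 1 M NaOH (1.0 equiv); then 2 M HCl to pH 2, NaCl, EtOAc extraction
Reagents that add atoms: water, O
Why: The active-site serine of the carboxylesterase adds to one ester carbonyl of 1, the tetrahedral intermediate releases methanol to leave an acyl-enzyme, and water hydrolyses the acyl-enzyme to the carboxylate. The closest known reaction type is the esterase-mediated monohydrolysis of prochiral 3-substituted and 3,3-disubstituted glutarate diesters to chiral half-esters. No ring is closed and no skeletal bond is formed; C3 becomes stereogenic only because its two CH2CO2CH3 arms cease to be identical. The configuration at C3 is controlled by the chiral binding pocket alone, which has to tell the hydrogen-bonding OH from the apolar CH3 when it presents one arm to the serine; hydrolysis of the pro-R arm, taken here as the enzyme's preference, gives the (S)-half-ester. The step needs enantiotopic-group selectivity, supplied by the enzyme and to be verified at lactone 5 by chiral GC, and mono- over di-hydrolysis, secured because the half-ester is an anion at pH 7 that binds poorly and because base uptake is stopped at one equivalent. Neutral buffer at 25 °C should leave the tertiary β-hydroxy ester free of retro-aldol cleavage and dehydration.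

Step 2
Reactants: 2 (3S)-3-hydroxy-5-methoxy-3-methyl-5-oxopentanoic acid
Product: 5 (R)-mevalonolactone [(4R)-4-hydroxy-4-methyloxan-2-one], via lithium half-ester carboxylate 3 (not isolated), via (R)-mevalonic acid 4 (not isolated)
Conditions: LiOH·H2O (1.0 equiv), MeOH, evaporate to dryness; LiBH4 (2.5 equiv), THF, 0 → 50 °C; 2 M HCl to pH 1–2, rt; continuous extraction with CH2Cl2
Reagents that add atoms: none
Why: LiBH4 reduces carboxylic esters but not carboxylate salts, so only the ester arm (future C4–C5) is taken to the alcohol and acid then closes the δ-lactone by intramolecular Fischer esterification; this choice of arm maps the (S)-half-ester onto the (R)-series, whereas borane reduction of the acid arm would lead to the enantiomeric lactone.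

Step 3
Reactants: 5 (R)-mevalonolactone
Product: 6 (3R)-3,5-dihydroxy-N-methoxy-N,3-dimethylpentanamide
Conditions: MeNHOMe·HCl (3 equiv), AlMe3 (3 equiv), CH2Cl2, 0 °C → rt; aqueous potassium sodium tartrate (KNaC4H4O6) work-up; used without storage
Reagents that add atoms: N,O-dimethylhydroxylamine hydrochloride, CNOC.Cl
Why: Weinreb aminolysis of a lactone: the chloro(methyl)aluminium amide formed in the flask from AlMe3 and the amine hydrochloride attacks the lactone carbonyl and opens the acyl–oxygen bond under non-acidic conditions, which installs the C1 N-methoxy-N-methylamide and frees the C5 primary alcohol while C3 is untouched.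

Step 4
Reactants: 6 (3R)-3,5-dihydroxy-N-methoxy-N,3-dimethylpentanamide
Product: 7 (3S)-3-hydroxy-5-iodo-N-methoxy-N,3-dimethylpentanamide
Conditions: PPh3 (1.3 equiv), imidazole (2 equiv), I2 (1.3 equiv), CH2Cl2, 0 °C → rt
Reagents that add atoms: iodine, II
Why: Appel-type iodination with PPh3, I2 and imidazole converts only the unhindered primary C5 hydroxyl into an alkoxyphosphonium ion that iodide displaces by SN2, the tertiary C3 alcohol being too hindered to be activated (the descriptor changes to S only because the iodoethyl arm now outranks the amide arm).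

Step 5
Reactants: 7 (3S)-3-hydroxy-5-iodo-N-methoxy-N,3-dimethylpentanamide
Product: 8 (3S)-5-iodo-N-methoxy-N,3-dimethyl-3-(triethylsilyloxy)pentanamide
Conditions: TESOTf (1.5 equiv), 2,6-lutidine (2.5 equiv), CH2Cl2, −78 → 0 °C
Reagents that add atoms: triethylsilyl trifluoromethanesulfonate, CC[Si](CC)(CC)OS(=O)(=O)C(F)(F)F
Why: Silylation of a hindered tertiary alcohol with a silyl triflate and 2,6-lutidine is standard practice, and the TES ether removes the only acidic proton before the organozinc and organolithium steps.

Step 6
Reactants: 8 (3S)-5-iodo-N-methoxy-N,3-dimethyl-3-(triethylsilyloxy)pentanamide; 9 1-bromo-2-methylprop-1-ene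
Product: 11 (3R)-N-methoxy-N,3,7-trimethyl-3-(triethylsilyloxy)oct-6-enamide, via alkylzinc iodide 10 (not isolated)
Conditions: Zn dust (activated with 1,2-dibromoethane and TMSCl, 3 mol % each), LiCl, THF, 25–40 °C; then 9 (1.5 equiv), PdCl2(dppf) (5 mol %), THF, 50 °C
Reagents that add atoms: none
Why: Direct LiCl-assisted zinc insertion into the primary alkyl iodide gives an alkylzinc iodide that does not attack the Weinreb amide, and Negishi cross-coupling with the alkenyl bromide at zerovalent palladium (formed in the flask from PdCl2(dppf); oxidative addition, transmetalation, reductive elimination) forms C5–C6, the wide-bite-angle ligand favouring reductive elimination over β-hydride elimination.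

Step 7
Reactants: 12 2,5-dibromohydroquinone (2,5-dibromobenzene-1,4-diol)
Product: 13 1,4-dibromo-2,5-bis(methoxymethoxy)benzene
Conditions: NaH (2.4 equiv), DMF, 0 °C; MOMCl (2.4 equiv), 0 °C → rt
Reagents that add atoms: chloromethyl methyl ether, COCCl
Why: Williamson etherification of the bis-phenoxide with chloromethyl methyl ether gives acetal protecting groups that withstand n-BuLi and assist the later bromine–lithium exchange by coordinating lithium.

Step 8
Reactants: 13 1,4-dibromo-2,5-bis(methoxymethoxy)benzene; 11 (3R)-N-methoxy-N,3,7-trimethyl-3-(triethylsilyloxy)oct-6-enamide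
Product: 16 (3R)-1-[4-bromo-2,5-bis(methoxymethoxy)phenyl]-3,7-dimethyl-3-(triethylsilyloxy)oct-6-en-1-one, via aryllithium 14 (not isolated), via lithium hemiaminal chelate 15 (not isolated)
Conditions: 13 (1.5 equiv), n-BuLi (1.45 equiv), THF, −78 °C; then 11 (1.0 equiv), THF, −78 → −40 °C; sat. aq. NH4Cl
Reagents that add atoms: none
Why: Bromine–lithium exchange with slightly less than one equivalent of n-BuLi at −78 °C stops at the monolithio stage because a second exchange on the electron-rich aryllithium is much slower, and the aryllithium then adds once to the amide in a Weinreb ketone synthesis since the chelated tetrahedral adduct 15 persists until the aqueous quench.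

Step 9
Reactants: 16 (3R)-1-[4-bromo-2,5-bis(methoxymethoxy)phenyl]-3,7-dimethyl-3-(triethylsilyloxy)oct-6-en-1-one
Product: 17 (3R)-1-(4-bromo-2,5-dihydroxyphenyl)-3-hydroxy-3,7-dimethyloct-6-en-1-one
Conditions: HCl (1.25 M in MeOH), MeOH–THF, 0 °C → rt, under argon; NaHCO3 quench as soon as conversion is complete
Reagents that add atoms: none
Why: Acid-catalysed methanolysis cleaves both aryl methoxymethyl acetals by transacetalisation and the tertiary silyl ether by solvolysis in one operation, and dilute acid at low temperature for a short time is chosen so that the tertiary β-hydroxy ketone should neither dehydrate nor add to the trisubstituted alkene.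

**Compound list**

1 | dimethyl 3-hydroxy-3-methylglutarate (dimethyl 3-hydroxy-3-methylpentanedioate) | COC(=O)CC(C)(O)CC(=O)OC | starting material
2 | (3S)-3-hydroxy-5-methoxy-3-methyl-5-oxopentanoic acid | COC(=O)C[C@@](C)(O)CC(=O)O | intermediate
3 | lithium (3S)-3-hydroxy-5-methoxy-3-methyl-5-oxopentanoate | COC(=O)C[C@@](C)(O)CC(=O)[O-].[Li+] | intermediate (not isolated)
4 | (R)-mevalonic acid, (3R)-3,5-dihydroxy-3-methylpentanoic acid | OCC[C@@](C)(O)CC(=O)O | intermediate (not isolated)
5 | (R)-mevalonolactone, (4R)-4-hydroxy-4-methyloxan-2-one | C[C@@]1(O)CCOC(=O)C1 | intermediate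
6 | (3R)-3,5-dihydroxy-N-methoxy-N,3-dimethylpentanamide | OCC[C@@](C)(O)CC(=O)N(C)OC | intermediate
7 | (3S)-3-hydroxy-5-iodo-N-methoxy-N,3-dimethylpentanamide | ICC[C@@](C)(O)CC(=O)N(C)OC | intermediate
8 | (3S)-5-iodo-N-methoxy-N,3-dimethyl-3-(triethylsilyloxy)pentanamide | ICC[C@@](C)(O[Si](CC)(CC)CC)CC(=O)N(C)OC | intermediate
9 | 1-bromo-2-methylprop-1-ene | CC(C)=CBr | starting material
10 | [(3S)-5-[methoxy(methyl)amino]-3-methyl-5-oxo-3-(triethylsilyloxy)pentyl]zinc iodide | I[Zn]CC[C@@](C)(O[Si](CC)(CC)CC)CC(=O)N(C)OC | intermediate (not isolated)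
11 | (3R)-N-methoxy-N,3,7-trimethyl-3-(triethylsilyloxy)oct-6-enamide | CC(C)=CCC[C@@](C)(O[Si](CC)(CC)CC)CC(=O)N(C)OC | intermediate
12 | 2,5-dibromohydroquinone (2,5-dibromobenzene-1,4-diol) | Oc1cc(Br)c(O)cc1Br | starting material
13 | 1,4-dibromo-2,5-bis(methoxymethoxy)benzene | COCOc1cc(Br)c(OCOC)cc1Br | intermediate
14 | [4-bromo-2,5-bis(methoxymethoxy)phenyl]lithium | [Li]c1cc(OCOC)c(Br)cc1OCOC | intermediate (not isolated)
15 | lithium (3R)-1-[4-bromo-2,5-bis(methoxymethoxy)phenyl]-1-[methoxy(methyl)amino]-3,7-dimethyl-3-(triethylsilyloxy)oct-6-en-1-olate (C1 epimers) | CC(C)=CCC[C@@](C)(O[Si](CC)(CC)CC)CC(O[Li])(N(C)OC)c1cc(OCOC)c(Br)cc1OCOC | intermediate (not isolated)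
16 | (3R)-1-[4-bromo-2,5-bis(methoxymethoxy)phenyl]-3,7-dimethyl-3-(triethylsilyloxy)oct-6-en-1-one | CC(C)=CCC[C@@](C)(O[Si](CC)(CC)CC)CC(=O)c1cc(OCOC)c(Br)cc1OCOC | intermediate
17 | (3R)-1-(4-bromo-2,5-dihydroxyphenyl)-3-hydroxy-3,7-dimethyloct-6-en-1-one | CC(C)=CCC[C@@](C)(O)CC(=O)c1cc(O)c(Br)cc1O | target

**Summary**

Total step count: 9. Longest linear sequence: 8 (steps 1–6, 8 and 9); step 7 prepares the aryl partner.

Steps most likely to fail:

Step 1. The esterase may discriminate poorly between the two enantiotopic ester arms, because CH3 and OH at C3 are both small, or may prefer the other arm. The half-ester and the lactone would then be of low enantiomeric purity. The fallback replaces reliance on the enzyme by separation of covalent diastereomers. It sets out from lactone 5 of insufficient purity, which is opened with (R)-1-phenylethylamine (neat, 70 °C) to the diastereomeric dihydroxy amides. The wanted diastereomer (3R)-3,5-dihydroxy-3-methyl-N-[(1R)-1-phenylethyl]pentanamide F1 is separated by crystallisation or chromatography, hydrolysed with aqueous NaOH at reflux and acidified with HCl, which closes the ring again. The fallback comes back at enantiomerically pure 5, and the route continues with step 3.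

Step 9. During acidic removal of the MOM groups the tertiary β-hydroxy ketone may lose water, after which the ortho phenol can close onto the enone in an oxa-Michael reaction. The tertiary alcohol or methanol may also add to the protonated trisubstituted alkene. The fallback avoids Brønsted acid by changing the phenol protecting group; it sets out from 12 and comes back at 17. Compound 12 is allylated (allyl bromide, K2CO3, acetone, reflux) to 1,4-dibromo-2,5-bis(prop-2-enyloxy)benzene F2. Bromine–lithium exchange (n-BuLi, THF, −78 °C) gives [4-bromo-2,5-bis(prop-2-enyloxy)phenyl]lithium F3, which adds to amide 11 to give the lithium hemiaminal adduct F4. Aqueous NH4Cl then gives (3R)-1-[4-bromo-2,5-bis(prop-2-enyloxy)phenyl]-3,7-dimethyl-3-(triethylsilyloxy)oct-6-en-1-one F5. The silyl ether is cleaved with HF·pyridine buffered with pyridine (THF, 0 °C) to (3R)-1-[4-bromo-2,5-bis(prop-2-enyloxy)phenyl]-3-hydroxy-3,7-dimethyloct-6-en-1-one F6. The allyl groups are finally transferred to morpholine with Pd(PPh3)4 (5 mol %) in THF at rt, which gives 17 under neutral conditions.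

Step 6. Zinc insertion may be sluggish, the alkylzinc may be protonated by adventitious water, or the C5 iodide may alkylate the amide oxygen internally before transmetalation; β-hydride elimination at palladium is a further possibility. The fallback is a copper-mediated alkylation; it sets out from iodide 8 and bromide 9 and comes back at 11. Bromide 9 is treated with t-BuLi (2 equiv, Et2O, −78 °C) to give (2-methylprop-1-enyl)lithium F7. CuI (0.5 equiv, −40 °C) converts this into lithium bis(2-methylprop-1-enyl)cuprate F8, which displaces the primary iodide of 8 between −40 and 0 °C in an SN2-type coupling. The Weinreb amide is expected to be inert to the cuprate at these temperatures.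

**Further compounds**

F1 | step 1 | (3R)-3,5-dihydroxy-3-methyl-N-[(1R)-1-phenylethyl]pentanamide | OCC[C@@](C)(O)CC(=O)N[C@H](C)c1ccccc1
F2 | step 9 | 1,4-dibromo-2,5-bis(prop-2-enyloxy)benzene | C=CCOc1cc(Br)c(OCC=C)cc1Br
F3 | step 9 | [4-bromo-2,5-bis(prop-2-enyloxy)phenyl]lithium | [Li]c1cc(OCC=C)c(Br)cc1OCC=C
F4 | step 9 | lithium (3R)-1-[4-bromo-2,5-bis(prop-2-enyloxy)phenyl]-1-[methoxy(methyl)amino]-3,7-dimethyl-3-(triethylsilyloxy)oct-6-en-1-olate (lithium hemiaminal adduct) | CC(C)=CCC[C@@](C)(O[Si](CC)(CC)CC)CC(O[Li])(N(C)OC)c1cc(OCC=C)c(Br)cc1OCC=C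
F5 | step 9 | (3R)-1-[4-bromo-2,5-bis(prop-2-enyloxy)phenyl]-3,7-dimethyl-3-(triethylsilyloxy)oct-6-en-1-one | CC(C)=CCC[C@@](C)(O[Si](CC)(CC)CC)CC(=O)c1cc(OCC=C)c(Br)cc1OCC=C
F6 | step 9 | (3R)-1-[4-bromo-2,5-bis(prop-2-enyloxy)phenyl]-3-hydroxy-3,7-dimethyloct-6-en-1-one | CC(C)=CCC[C@@](C)(O)CC(=O)c1cc(OCC=C)c(Br)cc1OCC=C
F7 | step 6 | (2-methylprop-1-enyl)lithium | [Li]C=C(C)C
F8 | step 6 | lithium bis(2-methylprop-1-enyl)cuprate | [Li+].CC(C)=C[Cu-]C=C(C)C
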